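Going from theta to beta multiplies the substrate charge by 2.24, and alpha has twice the partner of beta, yet the substrate left at 12.0 h reads 38%, 43% and 45%.

all flasks: initiator 10 mM

|  | substrate | partner | remark | time |
|---|---|---|---|---|
| theta | 0.067 M | 0.090 M | run made earlier |  |
| beta | 0.15 M | 0.090 M | run made earlier |  |
| alpha | 0.10 M | 0.18 M | run made earlier |  |
| flask | 0.10 M | 0.0900 M |  | 20 h |

| run | time / h | target / % | over-reaction product / % | substrate / % |
|---|---|---|---|---|
| theta | 0.833 | 4 | 0 | 95 |
| theta | 2.50 | 18 | 0 | 78 |
| theta | 4.00 | 21 | 0 | 72 |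
| theta | 6.00 | 34 | 4 | 64 |
| theta | 10.0 | 46 | 10 | 45 |
| theta | 12.0 | 50 | 14 | 38 |
| beta | 2.00 | 16 | 0 | 85 |
| beta | 4.00 | 29 | 4 | 75 |
| beta | 6.00 | 32 | 5 | 62 |
| beta | 8.00 | 41 | 6 | 55 |
| beta | 10.0 | 42 | 8 | 46 |
| beta | 12.0 | 45 | 16 | 43 |
| alpha | 2.50 | 18 | 2 | 81 |
| alpha | 5.00 | 31 | 1 | 68 |
| alpha | 8.00 | 39 | 10 | 55 |
| alpha | 10.0 | 45 | 8 | 47 |
| alpha | 12.0 | 46 | 13 | 45 |

(scatter of a reading: 2 percentage points)



* how much target the flask holds at 20 h, in percent of the substrate charged
* how much over-reaction product the flask holds at 20 h, in percent of the substrate charged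
* how much substrate the flask holds at 20 h, in percent of the substrate charged

So you can treat substrate in these runs as a first-order lag (pseudo-first-order decay). Pooling those three last readings, with their scatter, gives a reading of its time constant τ, the time in which substrate falls by a factor e: 13.8 h. My estimate for the flask at 20 h, with t the time since the start, is the fraction exp(−t/τ) of the charge, which leaves 23.5% substrate, so target and over-reaction product together hold 76.5%. At one partner per substrate, that conversion takes 0.0765 M, less than the 0.0900 M charged. τ does not split the sum between the two products.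

The forecast reads the runs as "first order in substrate and zero order in partner" and gives 49% target (43% to 54%), 29% over-reaction product (21% to 36%) and 22% substrate (17% to 30%). Its substrate differs from my 23.5%.

At 20 h the flask holds 48.7% target, 26.4% over-reaction product and 25.0% substrate, each inside the forecast's range.

    2 initiating radical → ended chains (k = 2.00 × 10⁷ M⁻¹ s⁻¹)
    initiator → 2 initiating radical (k = 0.0435 h⁻¹)
    substrate + initiating radical → chain carrier (k = 1.10 × 10⁶ M⁻¹ h⁻¹)
    target → over-reaction product (k = 0.0349 h⁻¹)
    partner + chain carrier → target + initiating radical (k = 3.47 × 10⁶ M⁻¹ h⁻¹)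

Starting from the theta run at its last reading, moving the substrate charge by itself leaves over-reaction product at 12.8%, as it was, while moving the time by itself takes it to 26.4%. Against the flask's 25.0%, τ gave 23.5%. For the same flask read at 8.0 h, τ gives 56.0% substrate, and that flask holds 53.4%.

(The numbers in the tables stem from a simulated flask with made-up constants, noise included.)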